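The route cuts both bonds around the carbinol carbon C1': the bond from quinone-ring carbon C2 (ring A of the naphthazarin) to C1', and the bond from the allylic C2'H2 to olefinic C3'. Because C1' sits between an sp2 ring carbon and a methylene that ends in the C3'=C4'Me2 unit, C1'–C2' maps onto a vinyl group on boron. One ligand-controlled, palladium-catalysed conjunctive coupling unites a halide-free tetra-MOM naphthyl(vinyl)boronate ate complex with 2-methylprop-1-enyl triflate. The ate complex comes from ortho-lithiation of the symmetric tetra-MOM arene and addition to vinyl pinacolboronate. The coupling forms both C–C bonds and sets C1' (S) as a C–B bond, later oxidised with retention.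

Key step: step 3

Remark on the chemistry: C1' of the target is S (alkannin series). The quinoid and benzenoid rings of a naphthazarin exchange by fast tautomerism, so the ring position of the side chain is fixed only formally.

Assumption: the sense of induction in step 3 is inferred by analogy with aryl migrations onto vinylboronates with this ligand family, and (Rp,Rp)-MandyPhos is written for the S boronate. If a Mosher analysis of alcohol 10 in the first run shows the opposite sense, the commercial (Sp,Sp) antipode is used with no other change.

Step 1
Reactants: 1 naphthazarin (5,8-dihydroxynaphthalene-1,4-dione)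
Product: 3 1,4,5,8-tetrakis(methoxymethoxy)naphthalene, via naphthalene-1,4,5,8-tetrol 2 (not isolated)
Conditions: Na2S2O4, Et2O/H2O, rt, Ar; organic layer dried and concentrated under Ar; then NaH (5 equiv), MOMCl (5 equiv), DMF, 0 °C to rt
Reagents that add atoms: chloromethyl methyl ether (MOMCl), COCCl
Why: Dithionite reduction of the quinone to the leuco compound followed by fourfold Williamson O-alkylation of its phenoxides with the hard electrophile MOMCl is a standard reductive etherification of naphthazarin, and the fully symmetric product has four equivalent ring C–H positions for the later lithiation.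

Step 2
Reactants: 4 isobutyraldehyde
Product: 5 2-methylprop-1-enyl trifluoromethanesulfonate
Conditions: Tf2O, 2,6-di-tert-butyl-4-methylpyridine, CH2Cl2, 0 °C to rt; distillation
Reagents that add atoms: triflic anhydride, O=S(=O)(OS(=O)(=O)C(F)(F)F)C(F)(F)F
Why: O-sulfonylation of the aldehyde and loss of its single α-proton to the hindered non-nucleophilic pyridine is the standard enol triflate synthesis from enolisable aldehydes, and only one product without E/Z isomerism is possible because the olefin terminus carries two methyl groups.

Step 3
Reactants: 3 1,4,5,8-tetrakis(methoxymethoxy)naphthalene (1.1 equiv), 6 vinylboronic acid pinacol ester, 5 2-methylprop-1-enyl trifluoromethanesulfonate (1.2 equiv)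
Product: 9 (S)-2-[4-methyl-1-(1,4,5,8-tetrakis(methoxymethoxy)naphthalen-2-yl)pent-3-en-1-yl]-4,4,5,5-tetramethyl-1,3,2-dioxaborolane, via 2-lithio-tetra-MOM-naphthalene 7 (not isolated), via lithium naphthyl(vinyl)boronate complex 8 (not isolated)
Conditions: n-BuLi (1.05 equiv), THF, 0 °C, 1 h; 6, −78 to 0 °C; then Pd(OAc)2 (2 mol%), (Rp,Rp)-1,1'-bis[bis(4-methoxy-3,5-dimethylphenyl)phosphino]-2,2'-bis[(S)-α-(dimethylamino)benzyl]ferrocene (MandyPhos ligand, 2.4 mol%), 5, THF, 60 °C; filtration through silica
Reagents that add atoms: none
Why: Oxidative addition of triflate 5 to zerovalent palladium gives a cationic alkenyl complex of divalent palladium that binds the vinyl group of the four-coordinate boronate 8 and triggers anti 1,2-migration of the naphthyl group from boron to the α-carbon (forming C2–C1') while the β-carbon bonds to palladium; reductive elimination then forms C2'–C3' and regenerates zerovalent palladium. The closest known reaction type is the enantioselective palladium-catalysed conjunctive cross-coupling of aryl(vinyl)boronate ate complexes with alkenyl and aryl triflates. No ring is closed. The new stereocentre C1' is controlled by the chiral ferrocenyl bisphosphine on palladium, which selects one enantiotopic face of the vinyl group of the achiral ate complex during the metallate shift, and the resulting secondary benzylic pinacol boronate is configurationally stable. The step needs chemoselectivity for the metallate shift over direct Suzuki-type transfer of the vinyl or naphthyl group; this is secured by the halide-free ate complex (made by MOM-directed deprotonation, with the arene in slight excess so that no butyl(vinyl)boronate forms), the weakly coordinating triflate and the wide-bite-angle ligand. Linear placement of the isopropylidene unit is guaranteed because C3' arrives as the sp2 carbon of the electrophile, so no allylic transposition can occur.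

Step 4
Reactants: 9 (S)-pinacol boronate
Product: 10 (S)-4-methyl-1-[1,4,5,8-tetrakis(methoxymethoxy)naphthalen-2-yl]pent-3-en-1-ol
Conditions: NaOH (3 M aq), H2O2 (30%), THF, 0 °C to rt
Reagents that add atoms: hydrogen peroxide, OO
Why: Hydroperoxide adds to boron and C1' migrates from boron to oxygen with retention (stereospecific boronate oxidation), so the S configuration passes into the alcohol, while the MOM ethers, the arene and the unactivated trisubstituted olefin are inert to cold alkaline peroxide.

Step 5
Reactants: 10 (S)-alcohol, 11 tiglic acid ((E)-2-methylbut-2-enoic acid)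
Product: 12 (S)-4-methyl-1-[1,4,5,8-tetrakis(methoxymethoxy)naphthalen-2-yl]pent-3-en-1-yl (E)-2-methylbut-2-enoate
Conditions: DCC, DMAP (cat.), CH2Cl2, 0 °C to rt
Reagents that add atoms: none
Why: Steglich esterification acylates the secondary alcohol through the N-acylpyridinium without touching the C1'–O bond, so configuration is retained, the E-tigloyl unit is the thermodynamically favoured isomer, and capping the oxygen now blocks its acid-induced addition to the C3'=C4' olefin in the last step.

Step 6
Reactants: 12 (S)-tetra-MOM tiglate
Product: 15 (S)-1-(5,8-dihydroxy-1,4-dioxo-1,4-dihydronaphthalen-2-yl)-4-methylpent-3-en-1-yl (E)-2-methylbut-2-enoate (alkannin tiglate), via 5,8-bis-MOM side-chain-ring quinone 13 (not isolated), via regioisomeric distal-ring quinone 14 (not isolated)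
Conditions: (NH4)2Ce(NO3)6 (2.2 equiv), MeCN/H2O, 0 °C, 15 min; EtOAc extraction; crude in THF, 3 M aq HCl, rt
Reagents that add atoms: water, O
Why: Tetravalent cerium oxidises one bis-MOM hydroquinone ring by two single-electron transfers with ipso attack of water (oxidative dealkylation) to give quinone 13 and/or its ring regioisomer 14; in both, the two remaining MOM ethers lie peri to a quinone carbonyl and are removed by dilute-acid acetal hydrolysis, both converge on 15 through naphthazarin tautomerism, and the electron-poor quinone disfavours ionisation at C1', which is not otherwise involved.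

Compound list
1 | naphthazarin (5,8-dihydroxynaphthalene-1,4-dione) | O=C1C=CC(=O)c2c(O)ccc(O)c12 | starting material
2 | naphthalene-1,4,5,8-tetrol (leuconaphthazarin, in equilibrium with its 2,3-dihydro diketo tautomer) | Oc1ccc(O)c2c(O)ccc(O)c12 | intermediate
3 | 1,4,5,8-tetrakis(methoxymethoxy)naphthalene | COCOc1ccc(OCOC)c2c(OCOC)ccc(OCOC)c12 | intermediate
4 | isobutyraldehyde | CC(C)C=O | starting material
5 | 2-methylprop-1-enyl trifluoromethanesulfonate | CC(C)=COS(=O)(=O)C(F)(F)F | intermediate
6 | vinylboronic acid pinacol ester | C=CB1OC(C)(C)C(C)(C)O1 | starting material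
7 | 2-lithio-1,4,5,8-tetrakis(methoxymethoxy)naphthalene | COCOc1cc([Li])c(OCOC)c2c(OCOC)ccc(OCOC)c12 | intermediate
8 | lithium [1,4,5,8-tetrakis(methoxymethoxy)naphthalen-2-yl](vinyl)(pinacolato)borate | [Li+].C=C[B-]1(OC(C)(C)C(C)(C)O1)c1cc(OCOC)c2c(OCOC)ccc(OCOC)c2c1OCOC | intermediate
9 | (S)-2-[4-methyl-1-(1,4,5,8-tetrakis(methoxymethoxy)naphthalen-2-yl)pent-3-en-1-yl]-4,4,5,5-tetramethyl-1,3,2-dioxaborolane | COCOc1cc([C@@H](B3OC(C)(C)C(C)(C)O3)CC=C(C)C)c(OCOC)c2c(OCOC)ccc(OCOC)c12 | intermediate
10 | (S)-4-methyl-1-[1,4,5,8-tetrakis(methoxymethoxy)naphthalen-2-yl]pent-3-en-1-ol | COCOc1cc([C@@H](O)CC=C(C)C)c(OCOC)c2c(OCOC)ccc(OCOC)c12 | intermediate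
11 | tiglic acid ((E)-2-methylbut-2-enoic acid) | C/C=C(\C)C(=O)O | starting material
12 | (S)-4-methyl-1-[1,4,5,8-tetrakis(methoxymethoxy)naphthalen-2-yl]pent-3-en-1-yl (E)-2-methylbut-2-enoate | C/C=C(\C)C(=O)O[C@@H](CC=C(C)C)c1cc(OCOC)c2c(OCOC)ccc(OCOC)c2c1OCOC | intermediate
13 | (S)-1-[5,8-bis(methoxymethoxy)-1,4-dioxo-1,4-dihydronaphthalen-2-yl]-4-methylpent-3-en-1-yl (E)-2-methylbut-2-enoate | C/C=C(\C)C(=O)O[C@@H](CC=C(C)C)C1=CC(=O)c2c(OCOC)ccc(OCOC)c2C1=O | intermediate
14 | (S)-1-[1,4-bis(methoxymethoxy)-5,8-dioxo-5,8-dihydronaphthalen-2-yl]-4-methylpent-3-en-1-yl (E)-2-methylbut-2-enoate | C/C=C(\C)C(=O)O[C@@H](CC=C(C)C)c1cc(OCOC)c2C(=O)C=CC(=O)c2c1OCOC | intermediate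
15 | (S)-1-(5,8-dihydroxy-1,4-dioxo-1,4-dihydronaphthalen-2-yl)-4-methylpent-3-en-1-yl (E)-2-methylbut-2-enoate (alkannin tiglate, CNP0373203.1) | C/C=C(\C)C(=O)O[C@@H](CC=C(C)C)C1=CC(=O)c2c(O)ccc(O)c2C1=O | target

Total step count: 6.
Longest linear sequence: 5 steps from naphthazarin (steps 1, 3, 4, 5, 6); step 2 is a one-step side branch.

Steps most likely to fail

Step 3. The coupling may suffer from direct Suzuki-type transfer of the vinyl or naphthyl group in place of the metallate shift, from incomplete or twofold lithiation of 3, or from weak facial discrimination with the ortho-alkoxy naphthyl migrating group. The fallback reaches the same carbinol by carbonyl chemistry. Setting out from 3, lithiation as in the route (through 7) and quenching with DMF should give 1,4,5,8-tetrakis(methoxymethoxy)naphthalene-2-carbaldehyde F1. Brown allylation with B-allyldiisopinocampheylborane prepared from (+)-α-pinene (Et2O, −78 °C, then NaOH/H2O2) is expected, by analogy with benzaldehyde, to add to the Si face and give (S)-1-[1,4,5,8-tetrakis(methoxymethoxy)naphthalen-2-yl]but-3-en-1-ol F2. Cross-metathesis of F2 with excess 2-methyl-2-butene and the second-generation Grubbs catalyst RuCl2(=CHPh)(H2IMes)(PCy3) then installs the isopropylidene terminus and rejoins the route at alcohol 10. The allyl-then-metathesis order avoids the branched adduct that a prenyl metal would give.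

Step 6. The tiglate may be lost by ionisation at C1' or by ester cleavage during oxidation and acid treatment, and over-oxidation of the second ring may erode material. The fallback moves the esterification to the end. Setting out from alcohol 10, the same oxidation with (NH4)2Ce(NO3)6 should give (S)-2-(1-hydroxy-4-methylpent-3-enyl)-5,8-bis(methoxymethoxy)naphthalene-1,4-dione F3 together with its ring regioisomer (S)-6-(1-hydroxy-4-methylpent-3-enyl)-5,8-bis(methoxymethoxy)naphthalene-1,4-dione F4. Dilute aqueous HCl in THF should convert both into alkannin F5. Tiglic acid 11 with DCC and catalytic DMAP then acylates the side-chain hydroxyl in preference to the two chelated peri-hydroxyls and rejoins the route at 15.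

Step 1. The leuco compound may re-oxidise in air before alkylation, the fourfold alkylation may stop short, and the diketo tautomer may alkylate on carbon. The fallback protects in two stages around an ordinary hydroquinone. Setting out from 1, MOMCl and iPr2NEt in CH2Cl2 should give 5,8-bis(methoxymethoxy)naphthalene-1,4-dione F6. Reduction with Na2S2O4 should give 5,8-bis(methoxymethoxy)naphthalene-1,4-diol F7, which has no stable diketo tautomer. NaH and MOMCl in DMF then rejoin the route at 3.

Further compounds
F1 | step 3 | 1,4,5,8-tetrakis(methoxymethoxy)naphthalene-2-carbaldehyde | COCOc1cc(C=O)c(OCOC)c2c(OCOC)ccc(OCOC)c12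
F2 | step 3 | (S)-1-[1,4,5,8-tetrakis(methoxymethoxy)naphthalen-2-yl]but-3-en-1-ol | COCOc1cc([C@@H](O)CC=C)c(OCOC)c2c(OCOC)ccc(OCOC)c12
F3 | step 6 | (S)-2-(1-hydroxy-4-methylpent-3-enyl)-5,8-bis(methoxymethoxy)naphthalene-1,4-dione | O[C@@H](CC=C(C)C)C1=CC(=O)c2c(OCOC)ccc(OCOC)c2C1=O
F4 | step 6 | (S)-6-(1-hydroxy-4-methylpent-3-enyl)-5,8-bis(methoxymethoxy)naphthalene-1,4-dione | O[C@@H](CC=C(C)C)c1cc(OCOC)c2C(=O)C=CC(=O)c2c1OCOC
F5 | step 6 | alkannin ((S)-5,8-dihydroxy-2-(1-hydroxy-4-methylpent-3-enyl)naphthalene-1,4-dione) | O[C@@H](CC=C(C)C)C1=CC(=O)c2c(O)ccc(O)c2C1=O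
F6 | step 1 | 5,8-bis(methoxymethoxy)naphthalene-1,4-dione | COCOc1ccc(OCOC)c2C(=O)C=CC(=O)c12
F7 | step 1 | 5,8-bis(methoxymethoxy)naphthalene-1,4-diol | COCOc1ccc(OCOC)c2c(O)ccc(O)c12
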